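The earlier runs and the new flask were generated by integration on assumed constants.

Q falls. In both earlier runs it is past its peak at the first reading, so I reckon with the fraction of Q left and not with the amount made.

all flasks: J 1.65 M

| flask | L | temperature | remark | time |
|---|---|---|---|---|
| red | 1 M | 32 °C | run made earlier |  |
| blue | 2.2 M | 49 °C | run made earlier |  |
| summer | 1.5 M | 55 °C |  | 3.0 d |
| midnight | 1.5 M |  | at 25 °C until 2.0 d, from then on at 55 °C | 3.0 d |
| winter | 1.5 M | 25 °C |  | 3.0 d |
| autumn | 1.5 M | 40 °C |  | 3.0 d |

- red (time / d: Q / %): 2.08: 10.5; 4.00: 7.2; 5.00: 6.9; 8.00: 5.3; 10.0: 3.3; 12.0: 2.6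
- blue (time / d: Q / %): 0.250: 7.0; 0.625: 4.5; 1.25: 2.3; 2.08: 0; 3.00: 0.3; 4.00: 0

(each reading ± 0.5 percentage points)



- the flask with the highest amount of Q, in percent of the L charged ("all alike" if they lie within 1.5 percentage points) (summer / midnight / winter / autumn / all alike)
- final Q, as a percentage of the L charged, in summer
- final Q, as a percentage of the L charged, in midnight
- final Q, as a percentage of the L charged, in winter
- final Q, as a percentage of the L charged, in autumn

The red readings give a decay constant k of 0.141 d⁻¹ and the blue ones 1.11 d⁻¹. Drawing ln k straight through these two temperatures gives 0.0600 d⁻¹ at 25 °C, 0.372 d⁻¹ at 40 °C and 2.31 d⁻¹ at 55 °C.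

I fold rate and time into one number, the exposure θ: k times time, summed leg by leg (a Damköhler number). It counts the lifetimes of Q a flask sits through, so exp(−θ) is the fraction of Q left, as long as no new Q forms. Winter has 0.180, autumn 1.12, summer 6.93. Midnight has 0.120 from its cold leg and 2.31 from its hot leg, together 2.43. Winter's exposure is the smallest, so I expect winter to hold the most Q.

Is one number enough? No: θ gives a fraction and not what it is a fraction of. Running the readings back to zero time gives 14.1% in red and 9.25% in blue, a gap far wider than the scatter of 0.5 percentage points. So I need a second number, the early plateau. For [L] = 1.5 M I take their mean, 11.7%, as a reading. That gives me 9.74% in winter, 3.82% in autumn, 1.03% in midnight and 0.0114% in summer.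

The forecast also names winter, with 11% there, 3.8% in autumn, 1.3% in midnight and 0.1% in summer. It “assumes formation is fast”, and its winter stands above mine.

The flasks give 12.3% in winter, 3.44% in autumn, 1.12% in midnight and 0.00565% in summer, so winter holds the most Q, as forecast.

    J → X (k = 0.0560 h⁻¹, Ea = 110 kJ mol⁻¹)
    L + J → Q (k = 0.00740 L mol⁻¹ h⁻¹, Ea = 91.0 kJ mol⁻¹)
    Q → D (k = 0.00220 h⁻¹, Ea = 104 kJ mol⁻¹)
    L → G (k = 0.0150 h⁻¹, Ea = 92.0 kJ mol⁻¹)
    (constants at 25 °C)

In midnight at 0.457 d, L has a half-life of 1.9 d by the step to G, shorter than the 4.9 d by the step to Q, and midnight ends with 86.0% as G. Its 12.7% of Q at the change, times exp(−θ) for the hot leg, gives 1.26% against the 1.12% found. Winter's 12.3%, carried on to 30.0 d with a further θ of 1.62, gives 2.43%, and that flask holds 2.97%.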